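**Retrosynthetic overview**
- The target comes from its tris-MOM ether. Both prenyl groups come from allyl groups by cross-metathesis with 2-methylbut-2-ene, and the allyl groups from aryl bromides by Stille coupling.
- The ring-A C5 bromide comes from para-bromination of a 2-hydroxy-4-(methoxymethoxy)benzophenone. The ring-B C2′ bromide is carried from the start.
- Aromatic ring A comes from dehydrogenation of a 6-aroyl-3-(methoxymethoxy)cyclohex-2-enone, a masked 4-aroylcyclohexane-1,3-dione.
- Key C–C bond (ring-A C1 to the carbonyl carbon): intermolecular aldol addition of the kinetic lithium enolate of 3-(methoxymethoxy)cyclohex-2-en-1-one to 2-bromo-3-(methoxymethoxy)benzaldehyde, followed by oxidation of the aldol.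
- Ring order: ring B is bought as an arene. The ring-A carbocycle is bought as cyclohexane-1,3-dione and becomes aromatic only after the fragment union.

Assumption: the target has no stereocentre and no stereogenic double bond, so the achiral compound itself is the required single species.

**Route**

Step 1
Reactants: 1 cyclohexane-1,3-dione
Product: 2 3-(methoxymethoxy)cyclohex-2-en-1-one
Conditions: MOMCl (1.2 equiv), i-Pr2NEt (1.5 equiv), CH2Cl2, 0 °C to rt
Reagents that add atoms: chloromethyl methyl ether (MOMCl), COCCl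
Why: O-alkylation of the 1,3-dione enolate by the hard electrophile MOMCl (enol ether formation) gives the vinylogous ester, which directs later enolisation to C6 and already carries the protecting group wanted on the ring-A 4-oxygen.

Step 2
Reactants: 3 2-bromo-3-hydroxybenzaldehyde
Product: 4 2-bromo-3-(methoxymethoxy)benzaldehyde
Conditions: MOMCl (1.3 equiv), i-Pr2NEt (1.6 equiv), CH2Cl2, 0 °C to rt
Reagents that add atoms: chloromethyl methyl ether (MOMCl), COCCl
Why: Williamson-type O-alkylation (MOM protection) of the phenol under mild amine base leaves the aldehyde and the aryl bromide untouched.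

Step 3
Reactants: 2 3-(methoxymethoxy)cyclohex-2-en-1-one; 4 2-bromo-3-(methoxymethoxy)benzaldehyde
Product: 7 6-[(2-bromo-3-(methoxymethoxy)phenyl)(hydroxy)methyl]-3-(methoxymethoxy)cyclohex-2-en-1-one (racemic diastereomer mixture), via lithium enolate 5 (not isolated), via lithium aldolate 6 (not isolated)
Conditions: 2 (1.1 equiv), LiN(i-Pr)2 (1.05 equiv, commercial solution), THF, −78 °C, 45 min; then 4 (1.0 equiv), −78 °C, 1 h; AcOH quench at −78 °C
Reagents that add atoms: none
Why: Stork–Danheiser-type kinetic deprotonation of the vinylogous ester at C6 gives the cross-conjugated lithium enolate, whose intermolecular aldol addition to the non-enolisable aldehyde forms the ring-A C1–carbonyl carbon bond; the two new stereocentres form without control and are both erased in steps 4 and 5.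

Step 4
Reactants: 7 6-[(2-bromo-3-(methoxymethoxy)phenyl)(hydroxy)methyl]-3-(methoxymethoxy)cyclohex-2-en-1-one
Product: 8 6-[2-bromo-3-(methoxymethoxy)benzoyl]-3-(methoxymethoxy)cyclohex-2-en-1-one
Conditions: Dess–Martin periodinane (1.3 equiv), pyridine (3 equiv), CH2Cl2, 0 °C to rt
Reagents that add atoms: none
Why: Dess–Martin oxidation of the secondary benzylic alcohol under buffered non-aqueous conditions gives the enolised β-diketone without retro-aldol or dehydration and removes the carbinol stereocentre.

Step 5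
Reactants: 8 6-[2-bromo-3-(methoxymethoxy)benzoyl]-3-(methoxymethoxy)cyclohex-2-en-1-one
Product: 9 [2-bromo-3-(methoxymethoxy)phenyl][2-hydroxy-4-(methoxymethoxy)phenyl]methanone
Conditions: DDQ (1.2 equiv), 1,4-dioxane, rt to 50 °C
Reagents that add atoms: none
Why: The enol of β-diketone 8 is a cyclohexa-1,3-dienol, i.e. a dihydroarene, so DDQ dehydrogenation (hydride abstraction, then proton loss) aromatises ring A to the hydrogen-bonded 2-hydroxybenzophenone and destroys the last stereocentre.

Step 6
Reactants: 9 [2-bromo-3-(methoxymethoxy)phenyl][2-hydroxy-4-(methoxymethoxy)phenyl]methanone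
Product: 10 [5-bromo-2-hydroxy-4-(methoxymethoxy)phenyl][2-bromo-3-(methoxymethoxy)phenyl]methanone
Conditions: NBS (1.0 equiv), MeCN, 0 °C, dark
Reagents that add atoms: N-bromosuccinimide, O=C1CCC(=O)N1Br
Why: Electrophilic aromatic bromination goes to ring-A C5, which is para to the free hydroxyl, ortho to the MOM ether and meta to the acyl group, whereas C3 is flanked by two oxygen substituents and ring B has only one donor beside a carbonyl and a bromine.

Step 7
Reactants: 10 [5-bromo-2-hydroxy-4-(methoxymethoxy)phenyl][2-bromo-3-(methoxymethoxy)phenyl]methanone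
Product: 11 [5-bromo-2,4-bis(methoxymethoxy)phenyl][2-bromo-3-(methoxymethoxy)phenyl]methanone
Conditions: MOMCl (3 equiv), i-Pr2NEt (4 equiv), CH2Cl2, 0 °C to 40 °C
Reagents that add atoms: chloromethyl methyl ether (MOMCl), COCCl
Why: O-alkylation (MOM protection) of the chelated phenol removes the nucleophile that could otherwise displace the neighbouring ring-B bromide to a xanthone under the basic fluoride conditions of step 8.

Step 8
Reactants: 11 [5-bromo-2,4-bis(methoxymethoxy)phenyl][2-bromo-3-(methoxymethoxy)phenyl]methanone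
Product: 12 [2,4-bis(methoxymethoxy)-5-(prop-2-en-1-yl)phenyl][3-(methoxymethoxy)-2-(prop-2-en-1-yl)phenyl]methanone
Conditions: CH2=CHCH2SnBu3 (3 equiv), Pd(P(t-Bu)3)2 (5 mol %), CsF (4.4 equiv), 1,4-dioxane, 100 °C
Reagents that add atoms: tributyl(prop-2-en-1-yl)stannane, C=CC[Sn](CCCC)(CCCC)CCCC
Why: Double Stille cross-coupling, in which the bulky electron-rich phosphine on zerovalent palladium and fluoride activation of the stannane allow coupling even at the di-ortho-substituted ring-B bromide, and the symmetric allyl group transfers without regiochemical ambiguity.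

Step 9
Reactants: 12 [2,4-bis(methoxymethoxy)-5-(prop-2-en-1-yl)phenyl][3-(methoxymethoxy)-2-(prop-2-en-1-yl)phenyl]methanone
Product: 13 [2,4-bis(methoxymethoxy)-5-(3-methylbut-2-en-1-yl)phenyl][3-(methoxymethoxy)-2-(3-methylbut-2-en-1-yl)phenyl]methanone
Conditions: 2-methylbut-2-ene (large excess), second-generation Grubbs catalyst RuCl2(=CHPh)(PCy3)(H2IMes) (10 mol %), CH2Cl2, 40 °C, sealed tube
Reagents that add atoms: 2-methylbut-2-ene, CC=C(C)C
Why: Olefin cross-metathesis of both terminal allyl groups with excess 2-methylbut-2-ene gives the trisubstituted prenyl alkenes, which are inert to further metathesis and have no E/Z issue.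

Step 10
Reactants: 13 [2,4-bis(methoxymethoxy)-5-(3-methylbut-2-en-1-yl)phenyl][3-(methoxymethoxy)-2-(3-methylbut-2-en-1-yl)phenyl]methanone
Product: 14 cudraphenone B, [2,4-dihydroxy-5-(3-methylbut-2-en-1-yl)phenyl][3-hydroxy-2-(3-methylbut-2-en-1-yl)phenyl]methanone
Conditions: 3 M aq. HCl, MeOH, 40 °C
Reagents that add atoms: none
Why: Acid-catalysed acetal cleavage (MOM deprotection) frees the three phenols under conditions mild enough to leave the ortho-prenyl groups uncyclised.

**Compound list**
1 | cyclohexane-1,3-dione | O=C1CCCC(=O)C1 | starting material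
2 | 3-(methoxymethoxy)cyclohex-2-en-1-one | COCOC1=CC(=O)CCC1 | intermediate
3 | 2-bromo-3-hydroxybenzaldehyde | O=Cc1cccc(O)c1Br | starting material
4 | 2-bromo-3-(methoxymethoxy)benzaldehyde | COCOc1cccc(C=O)c1Br | intermediate
5 | lithium 5-(methoxymethoxy)cyclohexa-1,5-dien-1-olate (kinetic enolate of 2, not isolated) | [Li]OC1=CCCC(OCOC)=C1 | intermediate
6 | lithium aldolate of 7 (not isolated, racemic diastereomer mixture) | COCOC1=CC(=O)C(CC1)C(O[Li])c1cccc(OCOC)c1Br | intermediate
7 | 6-[(2-bromo-3-(methoxymethoxy)phenyl)(hydroxy)methyl]-3-(methoxymethoxy)cyclohex-2-en-1-one (racemic diastereomer mixture) | COCOC1=CC(=O)C(CC1)C(O)c1cccc(OCOC)c1Br | intermediate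
8 | 6-[2-bromo-3-(methoxymethoxy)benzoyl]-3-(methoxymethoxy)cyclohex-2-en-1-one (racemic, enolised) | COCOC1=CC(=O)C(CC1)C(=O)c1cccc(OCOC)c1Br | intermediate
9 | [2-bromo-3-(methoxymethoxy)phenyl][2-hydroxy-4-(methoxymethoxy)phenyl]methanone | COCOc1ccc(C(=O)c2cccc(OCOC)c2Br)c(O)c1 | intermediate
10 | [5-bromo-2-hydroxy-4-(methoxymethoxy)phenyl][2-bromo-3-(methoxymethoxy)phenyl]methanone | COCOc1cc(O)c(C(=O)c2cccc(OCOC)c2Br)cc1Br | intermediate
11 | [5-bromo-2,4-bis(methoxymethoxy)phenyl][2-bromo-3-(methoxymethoxy)phenyl]methanone | COCOc1cc(OCOC)c(C(=O)c2cccc(OCOC)c2Br)cc1Br | intermediate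
12 | [2,4-bis(methoxymethoxy)-5-(prop-2-en-1-yl)phenyl][3-(methoxymethoxy)-2-(prop-2-en-1-yl)phenyl]methanone | COCOc1cc(OCOC)c(C(=O)c2cccc(OCOC)c2CC=C)cc1CC=C | intermediate
13 | [2,4-bis(methoxymethoxy)-5-(3-methylbut-2-en-1-yl)phenyl][3-(methoxymethoxy)-2-(3-methylbut-2-en-1-yl)phenyl]methanone | COCOc1cc(OCOC)c(C(=O)c2cccc(OCOC)c2CC=C(C)C)cc1CC=C(C)C | intermediate
14 | cudraphenone B | CC(C)=CCc1cc(C(=O)c2cccc(O)c2CC=C(C)C)c(O)cc1O | target

**Totals**
Total step count: 10.
Longest linear sequence: 9 steps (1 → 2 → 7 → 8 → 9 → 10 → 11 → 12 → 13 → 14; the branch from 3 through 4 is equally long).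

**Three steps most likely to fail, with fallbacks**

Step 5 (DDQ aromatisation; risk of sluggish hydride abstraction or loss of the enol MOM ether). The fallback sets out from 8 and comes back at 9. It replaces direct dehydrogenation by α-functionalisation and syn-elimination. Treating 8 with PhSeCl and pyridine in CH2Cl2 at 0 °C gives 6-[2-bromo-3-(methoxymethoxy)benzoyl]-3-(methoxymethoxy)-6-(phenylselanyl)cyclohex-2-en-1-one F1. Aqueous H2O2 in CH2Cl2 at 0 °C oxidises it to the selenoxide F2, which eliminates spontaneously to 6-[2-bromo-3-(methoxymethoxy)benzoyl]-3-(methoxymethoxy)cyclohexa-2,5-dien-1-one F3. This dienone tautomerises in the flask to phenol 9.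

Step 8 (double Stille coupling; the ring-B bromide sits between the aroyl group and a MOM ether, and the allyl group may isomerise to propenyl). The fallback sets out from 4 and comes back at 12. It installs the ring-B allyl group before the fragment union, where the bromide is flanked only by a formyl group. Stille coupling of 4 with CH2=CHCH2SnBu3 (Pd(PPh3)4, toluene, 100 °C) gives 3-(methoxymethoxy)-2-(prop-2-en-1-yl)benzaldehyde F4. Addition of enolate 5 at −78 °C gives the lithium aldolate F5, and acetic acid quench gives 6-[hydroxy(3-(methoxymethoxy)-2-(prop-2-en-1-yl)phenyl)methyl]-3-(methoxymethoxy)cyclohex-2-en-1-one F6. Dess–Martin oxidation gives 6-[3-(methoxymethoxy)-2-(prop-2-en-1-yl)benzoyl]-3-(methoxymethoxy)cyclohex-2-en-1-one F7. DDQ at rt gives [2-hydroxy-4-(methoxymethoxy)phenyl][3-(methoxymethoxy)-2-(prop-2-en-1-yl)phenyl]methanone F8; the terminal alkene is far less prone to oxidation than the dienol. NBS in MeCN at 0 °C gives [5-bromo-2-hydroxy-4-(methoxymethoxy)phenyl][3-(methoxymethoxy)-2-(prop-2-en-1-yl)phenyl]methanone F9. MOMCl and i-Pr2NEt give [5-bromo-2,4-bis(methoxymethoxy)phenyl][3-(methoxymethoxy)-2-(prop-2-en-1-yl)phenyl]methanone F10. A single Stille allylation at the unhindered ring-A bromide under the conditions of step 8 then gives 12.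

Step 10 (acidic removal of three MOM groups; risk of acid-catalysed cyclisation of ortho-prenylphenols to 2,2-dimethylchromans). The fallback sets out from 12 and comes back at 14. It reverses the order of the last two operations so that acid never meets a prenyl group. Treating 12 with 3 M aq. HCl in MeOH at 40 °C gives [2,4-dihydroxy-5-(prop-2-en-1-yl)phenyl][3-hydroxy-2-(prop-2-en-1-yl)phenyl]methanone F11, whose terminal allyl groups do not cyclise under these conditions. Cross-metathesis of the free triphenol with excess 2-methylbut-2-ene and second-generation Grubbs catalyst RuCl2(=CHPh)(PCy3)(H2IMes) in CH2Cl2 at 40 °C then gives 14 directly.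

**Further compounds**
F1 | step 5 | 6-[2-bromo-3-(methoxymethoxy)benzoyl]-3-(methoxymethoxy)-6-(phenylselanyl)cyclohex-2-en-1-one (racemic) | COCOC1=CC(=O)C(CC1)([Se]c1ccccc1)C(=O)c1cccc(OCOC)c1Br
F2 | step 5 | selenoxide of F1 (not isolated, stereoisomer mixture) | COCOC1=CC(=O)C(CC1)([Se](=O)c1ccccc1)C(=O)c1cccc(OCOC)c1Br
F3 | step 5 | 6-[2-bromo-3-(methoxymethoxy)benzoyl]-3-(methoxymethoxy)cyclohexa-2,5-dien-1-one (not isolated) | COCOC1=CC(=O)C(=CC1)C(=O)c1cccc(OCOC)c1Br
F4 | step 8 | 3-(methoxymethoxy)-2-(prop-2-en-1-yl)benzaldehyde | COCOc1cccc(C=O)c1CC=C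
F5 | step 8 | lithium aldolate of F6 (not isolated, racemic diastereomer mixture) | COCOC1=CC(=O)C(CC1)C(O[Li])c1cccc(OCOC)c1CC=C
F6 | step 8 | 6-[hydroxy(3-(methoxymethoxy)-2-(prop-2-en-1-yl)phenyl)methyl]-3-(methoxymethoxy)cyclohex-2-en-1-one (racemic diastereomer mixture) | COCOC1=CC(=O)C(CC1)C(O)c1cccc(OCOC)c1CC=C
F7 | step 8 | 6-[3-(methoxymethoxy)-2-(prop-2-en-1-yl)benzoyl]-3-(methoxymethoxy)cyclohex-2-en-1-one (racemic) | COCOC1=CC(=O)C(CC1)C(=O)c1cccc(OCOC)c1CC=C
F8 | step 8 | [2-hydroxy-4-(methoxymethoxy)phenyl][3-(methoxymethoxy)-2-(prop-2-en-1-yl)phenyl]methanone | COCOc1ccc(C(=O)c2cccc(OCOC)c2CC=C)c(O)c1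
F9 | step 8 | [5-bromo-2-hydroxy-4-(methoxymethoxy)phenyl][3-(methoxymethoxy)-2-(prop-2-en-1-yl)phenyl]methanone | COCOc1cc(O)c(C(=O)c2cccc(OCOC)c2CC=C)cc1Br
F10 | step 8 | [5-bromo-2,4-bis(methoxymethoxy)phenyl][3-(methoxymethoxy)-2-(prop-2-en-1-yl)phenyl]methanone | COCOc1cc(OCOC)c(C(=O)c2cccc(OCOC)c2CC=C)cc1Br
F11 | step 10 | [2,4-dihydroxy-5-(prop-2-en-1-yl)phenyl][3-hydroxy-2-(prop-2-en-1-yl)phenyl]methanone | C=CCc1cc(C(=O)c2cccc(O)c2CC=C)c(O)cc1O
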